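**Plan**
Retrosynthesis: after the O5/O6/O7 protecting groups are removed, the γ-pyrone of the reduced half is cut at C4–C4a and O1–C8a. Next come the C8a–N bond of the resulting enamine (back to a vinyl bromide), the aryl C6'–O8 ether bond, the aromatic chromone (C2'–C3' and O1'–C2'), and the CH2–CH2 bond of the dioxinone side chain.
Enabling feature: ring O1–C2–C3–C4 is fused to the carbocycle through C8a, which carries O1, and C4a, which carries the acyl carbon C4. A C8a-amino C8a=C4a enamine has this polarity (C4a nucleophilic, C8a electrophilic once acylated) towards the O=C–C=C=O unit of a β-ketoacyl ketene.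
Forward: the carbocycle comes from bromobenzene cis-dihydrodiol and is oxygenated (steps 1–4). The aromatic chromone is closed from paeonol (steps 5–8). Both halves are joined through O8 (step 10), Br is exchanged for morpholine (step 11), the γ-pyrone is closed last (step 12), and one acidolysis ends the route.
Stereochemistry: C7 and C8 are the enzymatically set carbinol carbons, and their C–O bonds are never broken. C6 comes from epoxidation anti to the 7,8-acetonide and C5 from SN2 opening of that epoxide. A trans-fused 6,7-diacetal then locks the half-chair and guards C5 and C8.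

Key step: step 12

Assumption: diol 1, the whole-cell dihydroxylation product of bromobenzene, is taken as a purchasable, enantiopure starting material.
Convention: the six carbocycle atoms keep their target locants (C4a, C5–C8, C8a). α is the ring face carrying O7 and O8, and β is the other face. PMB = 4-methoxybenzyl. BDA = 2,3-dimethoxybutane-2,3-diyl bridging O6 and O7, with both acetal carbons S and both methoxy groups axial.

Step 1
Reactants: 1 (1S,2S)-3-bromocyclohexa-3,5-diene-1,2-diol
Product: 2 (3aS,7aS)-4-bromo-2,2-dimethyl-3a,7a-dihydro-1,3-benzodioxole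
Conditions: Me2C(OMe)2, p-TsOH·H2O (cat.), CH2Cl2, 0 °C to rt; used at once
Reagents that add atoms: 2,2-dimethoxypropane, COC(C)(C)OC
Why: Acid-catalysed transketalisation (acetonide formation) of an arene cis-dihydrodiol is routine, touches neither C7 nor C8, and places a bulky dioxolane on the α face that steers the next step.

Step 2
Reactants: 2 (3aS,7aS)-4-bromo-2,2-dimethyl-3a,7a-dihydro-1,3-benzodioxole
Product: 3 (3aS,5aR,6aR,6bS)-4-bromo-2,2-dimethyl-3a,5a,6a,6b-tetrahydrooxireno[2,3-e][1,3]benzodioxole (5β,6β-epoxide)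
Conditions: mCPBA, CH2Cl2, 0 °C to rt
Reagents that add atoms: 3-chloroperbenzoic acid, O=C(OO)c1cccc(Cl)c1
Why: Prilezhaev epoxidation should pick the electron-richer, bromine-free C5=C6 double bond and deliver oxygen to the β face, anti to the dioxolane, which fixes the C6–O configuration of the target.

Step 3
Reactants: 3 5β,6β-epoxide
Product: 4 (3aS,4R,5S,7aS)-7-bromo-5-[(4-methoxybenzyl)oxy]-2,2-dimethyl-3a,4,5,7a-tetrahydro-1,3-benzodioxol-4-ol (5α-OPMB and 6β-OH)
Conditions: 4-MeOC6H4CH2OH (3 equiv), NaH (1.5 equiv), THF, 0 °C to reflux; H2O quench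
Reagents that add atoms: 4-methoxybenzyl alcohol, COc1ccc(CO)cc1
Why: SN2 opening of a vinyl epoxide by an alkoxide should occur with inversion at the allylic carbon C5, because C6 is shielded and deactivated by the neighbouring dioxolane oxygen, so O5 ends up α and trans to the 6β-hydroxyl, as hydroxide and methanol are known to do with this epoxide.

Step 4
Reactants: 4 5α-OPMB 6β-ol 7,8-acetonide
Product: 5 8a-bromo-5α-(4-methoxybenzyloxy)-6β,7α-O-BDA-cyclohex-8a(4a)-en-8α-ol
Conditions: butane-2,3-dione, HC(OMe)3, camphorsulfonic acid (cat.), MeOH, reflux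
Reagents that add atoms: butane-2,3-dione, CC(=O)C(C)=O; methanol, CO
Why: Butane-2,3-diacetal protection in acidic methanol first strips the acetonide and then, under thermodynamic control (trans-fused chair, two anomerically stabilised axial methoxy groups), bridges only the trans-diequatorial O6/O7 pair as in the shikimate and quinate series, so the pseudoaxial allylic 8α-hydroxyl is left free without separate differentiation of O7 and O8.

Step 5
Reactants: 6 1-(2-hydroxy-4-methoxyphenyl)ethanone (paeonol)
Product: 7 1-(5-bromo-2-hydroxy-4-methoxyphenyl)ethanone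
Conditions: NBS, MeCN, 0 °C to rt
Reagents that add atoms: N-bromosuccinimide, O=C1CCC(=O)N1Br
Why: Electrophilic aromatic bromination should go to C5, para to the chelated phenol and ortho to the methoxy group, because C3 between the two oxygen substituents is hindered.

Step 6
Reactants: 7 1-(5-bromo-2-hydroxy-4-methoxyphenyl)ethanone; 8 ethyl 3-phenylpropanoate
Product: 9 1-(5-bromo-2-hydroxy-4-methoxyphenyl)-5-phenylpentane-1,3-dione
Conditions: NaH (4 equiv), THF, reflux; then aq HCl, 0 °C
Reagents that add atoms: none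
Why: Crossed Claisen condensation of the acetophenone enolate with the ester, driven by deprotonation of the 1,3-diketone formed, is the standard entry to 2-(2-phenylethyl)chromones and leaves the aryl bromide alone.

Step 7
Reactants: 9 1-(5-bromo-2-hydroxy-4-methoxyphenyl)-5-phenylpentane-1,3-dione
Product: 10 6-bromo-7-methoxy-2-(2-phenylethyl)-4H-chromen-4-one
Conditions: conc. HCl (cat.), MeOH, reflux
Reagents that add atoms: none
Why: Acid-catalysed cyclodehydration of an o-hydroxyaryl 1,3-diketone (6-exo-trig addition of the phenol to the side-chain carbonyl, then loss of water) is the classical chromone ring closure.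

Step 8
Reactants: 10 6-bromo-7-methoxy-2-(2-phenylethyl)-4H-chromen-4-one
Product: 12 potassium trifluoro[7-methoxy-4-oxo-2-(2-phenylethyl)-4H-chromen-6-yl]borate, via pinacol boronate 11 (not isolated)
Conditions: B2pin2, PdCl2(dppf) (3 mol %), KOAc, 1,4-dioxane, 90 °C; filter, evaporate; then KHF2, MeOH/H2O, rt
Reagents that add atoms: bis(pinacolato)diboron, CC1(C)OB(OC1(C)C)B1OC(C)(C)C(C)(C)O1; potassium hydrogen difluoride, F.[F-].[K+]
Why: Miyaura borylation of the aryl bromide followed by fluoride exchange with KHF2 is a standard two-stage route to a crystalline aryltrifluoroborate, and the weak acetate base spares the chromone.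

Step 9
Reactants: 13 2,2,6-trimethyl-4H-1,3-dioxin-4-one; 14 benzyl bromide
Product: 16 2,2-dimethyl-6-(2-phenylethyl)-4H-1,3-dioxin-4-one, via lithium dienolate 15 (not isolated)
Conditions: LiN(iPr)2 (LDA), THF/DMPU, −78 °C; then BnBr, −78 to −20 °C
Reagents that add atoms: none
Why: γ-Alkylation of the extended lithium dienolate of the dioxinone with a reactive benzylic halide in the presence of a polar co-solvent is the known way to lengthen the C6 methyl group.

Step 10
Reactants: 5 8α-alcohol; 12 potassium aryltrifluoroborate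
Product: 17 6-{[8a-bromo-5α-(4-methoxybenzyloxy)-6β,7α-O-BDA-cyclohex-8a(4a)-en-8α-yl]oxy}-7-methoxy-2-(2-phenylethyl)-4H-chromen-4-one
Conditions: 12 (2 equiv), Cu(OAc)2·H2O (20 mol %), DMAP (40 mol %), 4 Å MS, O2 (1 atm), CH2Cl2, rt
Reagents that add atoms: none
Why: Chan–Lam oxidative etherification in its aryltrifluoroborate variant couples secondary aliphatic alcohols at room temperature under nearly neutral conditions, so only the O–H bond of 5 reacts, C8 keeps its configuration, and the alkenyl bromide, chromone, PMB ether and BDA acetal are not touched.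

Step 11
Reactants: 17 8-O-aryl vinyl bromide
Product: 18 morpholine enamine (17 with morpholin-4-yl in place of Br at C8a and the double bond at C8a=C4a)
Conditions: morpholine (1.2 equiv), Pd2(dba)3 (2.5 mol %), rac-BINAP (7.5 mol %), Cs2CO3 (1.5 equiv), toluene, 90 °C; filtered through Celite under Ar, evaporated, used crude
Reagents that add atoms: morpholine, C1COCCN1
Why: Buchwald–Hartwig-type amination of an alkenyl bromide with a secondary amine replaces Br at C8a without moving the double bond, which should give the enamine as one regioisomer that ketone condensation could not guarantee, and the carbonate base is chosen to spare the chromone.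

Step 12
Reactants: 18 morpholine enamine; 16 2,2-dimethyl-6-(2-phenylethyl)-4H-1,3-dioxin-4-one
Product: 21 5-O-PMB-6,7-O-BDA derivative of the target, via acylketene 19 (not isolated), via C-acylated enaminone 20 (not isolated)
Conditions: 16 (3 equiv, added slowly), toluene, 110 °C, Ar
Reagents that add atoms: none
Why: Heating makes 16 lose acetone in a retro-hetero-Diels–Alder reaction, and the ketene carbon of the acylketene 19 so formed (the future C4) is attacked by the nucleophilic β-carbon C4a of enamine 18, proton transfer leading to the vinylogous amide 20. The enolised side-chain carbonyl oxygen of 20 (the future O1) then adds to C8a in a 6-endo-trig oxa-Michael closure and morpholine is expelled, so that C4–C4a, O1–C8a and the γ-pyrone ring are made in one flask, overall a formal hetero-[4+2] cycloaddition followed by β-elimination. The closest known reaction type is the annulation of 1-morpholinocyclohexene with diketene or with 2,2,6-trimethyl-1,3-dioxin-4-one to give 2-methyl-5,6,7,8-tetrahydrochromone. No stereocentre is created, and C5 to C8 only have to survive. The step needs acylation at C4a rather than C8, which is secured because the double bond sits at C8a=C4a where the bromide left it, and it needs intact allylic C5–O and C8–O bonds, which the trans-fused BDA ring secures by holding C5–OPMB and C8–H pseudo-equatorial, close to the nodal plane of the enamine π system, so that neither expulsion of the 5-alkoxy group nor tautomerisation through C8 has good orbital overlap. The medium stays neutral and aprotic, and 16 is used in excess because the morpholine that is released consumes part of 19.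

Step 13
Reactants: 21 5-O-PMB-6,7-O-BDA derivative of the target
Product: 22 (5S,6R,7S,8S)-5,6,7-trihydroxy-8-{[7-methoxy-4-oxo-2-(2-phenylethyl)-4H-chromen-6-yl]oxy}-2-(2-phenylethyl)-5,6,7,8-tetrahydro-4H-chromen-4-one
Conditions: TFA/H2O (9:1), 1,3-dimethoxybenzene (3 equiv), CH2Cl2, 0 °C to rt
Reagents that add atoms: none
Why: In this global acidolysis the PMB ether ionises to the 4-methoxybenzyl cation (removed by Friedel–Crafts capture on 1,3-dimethoxybenzene) and the BDA acetal hydrolyses at its acetal carbons, while the ring C–O bonds stay intact because cations at C5 or C8 would be attached to the electron-poor pyranone, so all four stereocentres are retained.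

**Compound list**
1 | (1S,2S)-3-bromocyclohexa-3,5-diene-1,2-diol | O[C@@H]1C(Br)=CC=C[C@@H]1O | starting material
2 | (3aS,7aS)-4-bromo-2,2-dimethyl-3a,7a-dihydro-1,3-benzodioxole | CC1(C)O[C@@H]2C(Br)=CC=C[C@@H]2O1 | intermediate
3 | (3aS,5aR,6aR,6bS)-4-bromo-2,2-dimethyl-3a,5a,6a,6b-tetrahydrooxireno[2,3-e][1,3]benzodioxole | CC1(C)O[C@@H]2C(Br)=C[C@H]3O[C@H]3[C@@H]2O1 | intermediate
4 | (3aS,4R,5S,7aS)-7-bromo-5-[(4-methoxybenzyl)oxy]-2,2-dimethyl-3a,4,5,7a-tetrahydro-1,3-benzodioxol-4-ol | CC1(C)O[C@@H]2C(Br)=C[C@H](OCc3ccc(OC)cc3)[C@@H](O)[C@@H]2O1 | intermediate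
5 | 8a-bromo-5α-(4-methoxybenzyloxy)-6β,7α-O-BDA-cyclohex-8a(4a)-en-8α-ol | O[C@@H]1C(Br)=C[C@H](OCc3ccc(OC)cc3)[C@H]2O[C@](C)(OC)[C@@](C)(OC)O[C@H]12 | intermediate
6 | 1-(2-hydroxy-4-methoxyphenyl)ethanone (paeonol) | COc1ccc(C(C)=O)c(O)c1 | starting material
7 | 1-(5-bromo-2-hydroxy-4-methoxyphenyl)ethanone | COc1cc(O)c(C(C)=O)cc1Br | intermediate
8 | ethyl 3-phenylpropanoate | CCOC(=O)CCc1ccccc1 | starting material
9 | 1-(5-bromo-2-hydroxy-4-methoxyphenyl)-5-phenylpentane-1,3-dione | COc1cc(O)c(C(=O)CC(=O)CCc2ccccc2)cc1Br | intermediate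
10 | 6-bromo-7-methoxy-2-(2-phenylethyl)-4H-chromen-4-one | COc1cc2oc(CCc3ccccc3)cc(=O)c2cc1Br | intermediate
11 | 7-methoxy-2-(2-phenylethyl)-6-(4,4,5,5-tetramethyl-1,3,2-dioxaborolan-2-yl)-4H-chromen-4-one | COc1cc2oc(CCc3ccccc3)cc(=O)c2cc1B1OC(C)(C)C(C)(C)O1 | intermediate
12 | potassium trifluoro[7-methoxy-4-oxo-2-(2-phenylethyl)-4H-chromen-6-yl]borate | COc1cc2oc(CCc3ccccc3)cc(=O)c2cc1[B-](F)(F)F.[K+] | intermediate
13 | 2,2,6-trimethyl-4H-1,3-dioxin-4-one | CC1=CC(=O)OC(C)(C)O1 | starting material
14 | benzyl bromide | BrCc1ccccc1 | starting material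
15 | lithium dienolate of 13 | [Li+].C=C1C=C([O-])OC(C)(C)O1 | intermediate
16 | 2,2-dimethyl-6-(2-phenylethyl)-4H-1,3-dioxin-4-one | CC1(C)OC(=O)C=C(CCc2ccccc2)O1 | intermediate
17 | 8-O-aryl vinyl bromide (8α-aryloxy, 5α-OPMB, 6β,7α-O-BDA, Br at C8a) | COc1cc2oc(CCc3ccccc3)cc(=O)c2cc1O[C@@H]1C(Br)=C[C@H](OCc3ccc(OC)cc3)[C@H]2O[C@](C)(OC)[C@@](C)(OC)O[C@H]12 | intermediate
18 | morpholine enamine (morpholin-4-yl at C8a, C8a=C4a) | COc1cc2oc(CCc3ccccc3)cc(=O)c2cc1O[C@@H]1C(N3CCOCC3)=C[C@H](OCc3ccc(OC)cc3)[C@H]2O[C@](C)(OC)[C@@](C)(OC)O[C@H]12 | intermediate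
19 | 3-oxo-5-phenylpent-1-en-1-one (acylketene) | O=C=CC(=O)CCc1ccccc1 | intermediate
20 | C4a-(3-oxo-5-phenylpentanoyl) enaminone | COc1cc2oc(CCc3ccccc3)cc(=O)c2cc1O[C@@H]1C(N3CCOCC3)=C(C(=O)CC(=O)CCc3ccccc3)[C@H](OCc3ccc(OC)cc3)[C@H]2O[C@](C)(OC)[C@@](C)(OC)O[C@H]12 | intermediate
21 | 5-O-PMB-6,7-O-BDA derivative of the target | COc1cc2oc(CCc3ccccc3)cc(=O)c2cc1O[C@@H]1c2oc(CCc3ccccc3)cc(=O)c2[C@H](OCc2ccc(OC)cc2)[C@H]2O[C@](C)(OC)[C@@](C)(OC)O[C@H]12 | intermediate
22 | (5S,6R,7S,8S)-5,6,7-trihydroxy-8-{[7-methoxy-4-oxo-2-(2-phenylethyl)-4H-chromen-6-yl]oxy}-2-(2-phenylethyl)-5,6,7,8-tetrahydro-4H-chromen-4-one | COc1cc2oc(CCc3ccccc3)cc(=O)c2cc1O[C@@H]1c2oc(CCc3ccccc3)cc(=O)c2[C@H](O)[C@@H](O)[C@@H]1O | target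

Total step count: 13.
Longest linear sequence: 8 steps (steps 1–4 and 10–13 from 1, or equally steps 5–8 and 10–13 from 6).

**Steps most likely to fail**

Step 10 (O-arylation).
- Risk: transmetalation and C–O reductive elimination at copper may be slowed by the pseudoaxial, doubly flanked hydroxyl and by the ortho-methoxy group of the borate. Protodeboronation and oxidation of the aryl donor would then outrun etherification.
- Fallback (sets out from 5 and crude boronate 11, returns at 17): the C8–O bond is made instead of the aryl–O bond, by double inversion. Mitsunobu reaction of 5 with 4-nitrobenzoic acid (PPh3, DIAD, toluene) should give the inverted 8β-(4-nitrobenzoate) F1. Methanolysis (K2CO3, MeOH) should then give the 8β-alcohol F2. Oxidation of 11 with NaBO3·4H2O in THF/H2O should give 6-hydroxy-7-methoxy-2-(2-phenylethyl)chromone F3. A second Mitsunobu reaction of F2 with F3 inverts C8 again and delivers 17. Displacing an equatorial oxyphosphonium group in a locked ring is the kind of inversion used to turn gluco- into galacto-configured pyranosides.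

Step 11 (enamine formation).
- Risk: zerovalent palladium may ionise the allylic C8 aryl ether, morpholine or base may attack the chromone, and oxidative addition next to the bulky aryloxy group may be slow.
- Fallback (sets out from 5, returns at 21): the order of events is changed so that no aryl ether and no chromone is present during the amination. Silylation of 5 (TBSOTf, 2,6-lutidine, CH2Cl2) gives the 8-O-TBS ether F4. Amination under the standard strong-base conditions (morpholine, Pd2(dba)3, rac-BINAP, NaOtBu, toluene, 90 °C) gives the silyloxy enamine F5. Heating F5 with 16 in toluene at 110 °C gives the 8-O-TBS tetrahydrochromone F6. HF·pyridine in THF frees the 8α-alcohol F7, and Chan–Lam coupling of F7 with 12 under the conditions of step 10 gives 21.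

Step 12 (pyranone annulation).
- Risk: at 110 °C the enamine may erode (loss of the 5-alkoxy group, migration of the double bond towards C8, hydrolysis by adventitious water). The acylketene may also dimerise faster than it acylates the hindered C4a.
- Fallback (sets out from 18, returns at 21): the ring is built in two stages at or below room temperature. Carboxylation of 4-phenylbut-1-yne (n-BuLi, CO2) gives 5-phenylpent-2-ynoic acid F8. Oxalyl chloride with catalytic DMF gives 5-phenylpent-2-ynoyl chloride F9. Stork acylation of 18 with F9 (Et3N, CH2Cl2, −20 °C) gives the C4a-alkynoyl enaminone F10. Aqueous acetic acid in THF hydrolyses the vinylogous amide to the acetylenic β-diketone F11. The C8a enol oxygen of F11 adds 6-endo-dig to the ynone, the known cyclisation of acetylenic β-diketones to γ-pyrones, and this gives 21.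

Further compounds
F1 | step 10 | 8β-(4-nitrobenzoate) of the C8 epimer of 5 | O=C(O[C@H]1C(Br)=C[C@H](OCc2ccc(OC)cc2)[C@H]2O[C@](C)(OC)[C@@](C)(OC)O[C@H]12)c1ccc(cc1)[N+](=O)[O-]
F2 | step 10 | C8 epimer of 5 (8β-alcohol) | O[C@H]1C(Br)=C[C@H](OCc2ccc(OC)cc2)[C@H]2O[C@](C)(OC)[C@@](C)(OC)O[C@H]12
F3 | step 10 | 6-hydroxy-7-methoxy-2-(2-phenylethyl)-4H-chromen-4-one | COc1cc2oc(CCc3ccccc3)cc(=O)c2cc1O
F4 | step 11 | 8-O-tert-butyldimethylsilyl ether of 5 | CC(C)(C)[Si](C)(C)O[C@@H]1C(Br)=C[C@H](OCc2ccc(OC)cc2)[C@H]2O[C@](C)(OC)[C@@](C)(OC)O[C@H]12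
F5 | step 11 | morpholine enamine derived from F4 | CC(C)(C)[Si](C)(C)O[C@@H]1C(N2CCOCC2)=C[C@H](OCc2ccc(OC)cc2)[C@H]2O[C@](C)(OC)[C@@](C)(OC)O[C@H]12
F6 | step 11 | 8-O-TBS-5-O-PMB-6,7-O-BDA-2-(2-phenylethyl)-5,6,7,8-tetrahydrochromone | CC(C)(C)[Si](C)(C)O[C@@H]1c2oc(CCc3ccccc3)cc(=O)c2[C@H](OCc2ccc(OC)cc2)[C@H]2O[C@](C)(OC)[C@@](C)(OC)O[C@H]12
F7 | step 11 | 8α-hydroxy-5-O-PMB-6,7-O-BDA-2-(2-phenylethyl)-5,6,7,8-tetrahydrochromone | O[C@@H]1c2oc(CCc3ccccc3)cc(=O)c2[C@H](OCc2ccc(OC)cc2)[C@H]2O[C@](C)(OC)[C@@](C)(OC)O[C@H]12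
F8 | step 12 | 5-phenylpent-2-ynoic acid | O=C(O)C#CCCc1ccccc1
F9 | step 12 | 5-phenylpent-2-ynoyl chloride | O=C(Cl)C#CCCc1ccccc1
F10 | step 12 | C4a-(5-phenylpent-2-ynoyl) enaminone | COc1cc2oc(CCc3ccccc3)cc(=O)c2cc1O[C@@H]1C(N3CCOCC3)=C(C(=O)C#CCCc3ccccc3)[C@H](OCc3ccc(OC)cc3)[C@H]2O[C@](C)(OC)[C@@](C)(OC)O[C@H]12
F11 | step 12 | acetylenic β-diketone (C8a enol form) | COc1cc2oc(CCc3ccccc3)cc(=O)c2cc1O[C@@H]1C(O)=C(C(=O)C#CCCc3ccccc3)[C@H](OCc3ccc(OC)cc3)[C@H]2O[C@](C)(OC)[C@@](C)(OC)O[C@H]12
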